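**Retrosynthetic overview**
- Ring C (the pyran-4-one) is closed late from a 2'-hydroxychalcone (I2/DMSO). The chalcone comes from a benzodioxane aldehyde and a dibenzyl-protected phloroacetophenone, and three benzyl ethers are removed last.
- The aldehyde and the CH2OH group both come from one trans diester (LiAlH4, then MnO2).
- Key disconnection: the bond from the guaiacyl ring to the dioxane C–H carbon, made by rhodium-catalysed enantioselective 1,4-addition of an arylboronic acid to a flat, achiral 1,4-benzodioxine-2-carboxylate; base then sets the trans ring.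
- Enabling feature: in the 1,4-dioxane ring the aryl-bearing carbon (bonded to the oxygen on C-3' of ring B) is next to the carbon carrying CH2OH (bonded to the oxygen on C-4'). With CH2OH raised to CO2Me and that ring C–C bond to C=C, the aryl-bearing carbon becomes the β-carbon of a cyclic β-aryloxy acrylate.
- Ring order: dioxine ring (O-alkylation, formylation, copper-catalysed O-arylation on methyl 5-bromovanillate), then the two stereocentres, then ring C; ring A, ring B and the guaiacyl ring are bought.

Key step: step 3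

Assumption: methyl 3-bromo-4-hydroxy-5-methoxybenzoate, [4-(benzyloxy)-3-methoxyphenyl]boronic acid and 2'-hydroxy-4',6'-bis(benzyloxy)acetophenone are taken as catalogue compounds.
Remark: the dioxane ring of the target is trans with both stereocentres R. Benzodioxine locants below: C-2 carries the ester or CH2OH group, C-3 the aryl group.

**Step 1**
Reactants: 1 methyl 3-bromo-4-hydroxy-5-methoxybenzoate; 2 methyl bromoacetate
Product: 3 methyl 3-bromo-5-methoxy-4-(2-methoxy-2-oxoethoxy)benzoate
Conditions: K2CO3, DMF, rt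
Reagents that add atoms: none
Why: Williamson ether synthesis, in which the phenoxide of 1 (acidified by the para ester and the ortho bromine) displaces bromide from the α-bromo ester by SN2; no stereocentre is formed.

**Step 2**
Reactants: 3 methyl 3-bromo-5-methoxy-4-(2-methoxy-2-oxoethoxy)benzoate; 4 methyl formate
Product: 6 dimethyl 8-methoxy-1,4-benzodioxine-2,6-dicarboxylate, via sodium formyl-ester enolate 5 (not isolated)
Conditions: NaH, THF, 0 °C to rt; evaporate; then CuI (10 mol %), 1,10-phenanthroline (20 mol %), DMF, 100 °C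
Reagents that add atoms: none
Why: Crossed Claisen formylation of the only enolisable ester by non-enolisable methyl formate is driven by formation of the stabilised β-oxo-ester enolate 5, whose oxygen then undergoes copper-catalysed intramolecular Ullmann-type O-arylation with the ortho C–Br bond (six-membered ring closure; C-arylation would need a four-membered ring), as known for 1,3-dicarbonyl enolates giving 4H-chromenes and benzofurans; the bromine position fixes the regiochemistry of the dioxine ring and no stereocentre is formed.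

**Step 3**
Reactants: 6 dimethyl 8-methoxy-1,4-benzodioxine-2,6-dicarboxylate; 7 [4-(benzyloxy)-3-methoxyphenyl]boronic acid
Product: 8 dimethyl (2R,3R)-3-[4-(benzyloxy)-3-methoxyphenyl]-8-methoxy-2,3-dihydro-1,4-benzodioxine-2,6-dicarboxylate (cis)
Conditions: [Rh(OH)(BINAP)]2 (3 mol %, used as whichever enantiomer delivers 3R), 7 (3 equiv), 1,4-dioxane/H2O (10:1), 60 °C
Reagents that add atoms: none
Why: Proposed new method: transmetalation of boronic acid 7 to the hydroxorhodium–BINAP complex gives an aryl–rhodium species that inserts the C2=C3 bond of 6 with the aryl group going to C-3 (the β-carbon of the acrylate, made electrophilic by the C-2 ester) and rhodium to C-2 as an oxa-π-allyl enolate, which water protonates to release 8 and the hydroxorhodium catalyst. The closest known reaction type is the Hayashi–Miyaura rhodium/BINAP 1,4-addition of arylboronic acids, established for β-aryloxy enones (chromones to flavanones) and for 1-nitrocyclohexene, a cyclic trisubstituted acceptor with an exocyclic activating group; a 2,3-dioxygenated cyclic acrylate has not been used. No ring is closed. The C-3 stereocentre (C–Ar) is set by the ligand, which lets the planar, achiral dioxine react through only one of its enantiotopic faces; the BINAP enantiomer is chosen to give 3R (aryl delivered to the β-carbon face on which the α-carbon, the β-substituent and the β-hydrogen run counterclockwise), and the C-2 stereocentre arises on protonation of the enolate, expected from the face away from the new aryl group (cis), which is not decisive because step 4 equilibrates C-2. The step needs 1,4- over 1,2-selectivity, secured by the inertness of ester carbonyls towards aryl–rhodium species, and protonation rather than β-aryloxide elimination of the enolate, favoured by the water-rich base-free medium, the moderate temperature and a ring that holds the C3–O4 bond out of plane with the C2–Rh bond. Any trans epimer 9 formed alongside is carried on together with 8.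

**Step 4**
Reactants: 8 dimethyl (2R,3R)-3-[4-(benzyloxy)-3-methoxyphenyl]-8-methoxy-2,3-dihydro-1,4-benzodioxine-2,6-dicarboxylate (cis)
Product: 9 dimethyl (2S,3R)-3-[4-(benzyloxy)-3-methoxyphenyl]-8-methoxy-2,3-dihydro-1,4-benzodioxine-2,6-dicarboxylate (trans)
Conditions: NaOMe (0.2 equiv), MeOH/THF, 0 °C to rt
Reagents that add atoms: none
Why: Base-mediated epimerisation through the ester enolate at C-2 should funnel the material to the thermodynamically preferred trans (diequatorial) 2,3-disubstituted benzodioxane, so C-2 becomes S under thermodynamic control while the non-acidic C-3 centre keeps the R configuration set in step 3.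

**Step 5**
Reactants: 9 dimethyl (2S,3R)-3-[4-(benzyloxy)-3-methoxyphenyl]-8-methoxy-2,3-dihydro-1,4-benzodioxine-2,6-dicarboxylate (trans)
Product: 10 [(2R,3R)-3-[4-(benzyloxy)-3-methoxyphenyl]-8-methoxy-2,3-dihydro-1,4-benzodioxine-2,6-diyl]dimethanol (trans)
Conditions: LiAlH4, THF, 0 °C; aqueous work-up
Reagents that add atoms: none
Why: Ester reduction with LiAlH4 converts both methyl esters into primary alcohols without touching aryl or benzyl ethers, and C-2 (now R by the priority change, same spatial arrangement) is no longer epimerisable.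

**Step 6**
Reactants: 10 [(2R,3R)-3-[4-(benzyloxy)-3-methoxyphenyl]-8-methoxy-2,3-dihydro-1,4-benzodioxine-2,6-diyl]dimethanol (trans)
Product: 11 (2R,3R)-3-[4-(benzyloxy)-3-methoxyphenyl]-2-(hydroxymethyl)-8-methoxy-2,3-dihydro-1,4-benzodioxine-6-carbaldehyde
Conditions: MnO2 (activated), CH2Cl2, rt
Reagents that add atoms: none
Why: Chemoselective benzylic oxidation, in which activated MnO2 oxidises only the benzylic alcohol and leaves the aliphatic CH2OH and both stereocentres alone.

**Step 7**
Reactants: 11 (2R,3R)-3-[4-(benzyloxy)-3-methoxyphenyl]-2-(hydroxymethyl)-8-methoxy-2,3-dihydro-1,4-benzodioxine-6-carbaldehyde; 12 1-[2,4-bis(benzyloxy)-6-hydroxyphenyl]ethan-1-one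
Product: 13 (2E)-1-[2,4-bis(benzyloxy)-6-hydroxyphenyl]-3-[(2R,3R)-3-[4-(benzyloxy)-3-methoxyphenyl]-2-(hydroxymethyl)-8-methoxy-2,3-dihydro-1,4-benzodioxin-6-yl]prop-2-en-1-one
Conditions: KOH (aq. 50 %), EtOH/THF, rt
Reagents that add atoms: none
Why: Claisen–Schmidt condensation, in which the enolate of the ortho-hydroxyacetophenone adds to the non-enolisable aldehyde and E1cB loss of water gives the conjugated E-enone; the stereocentres carry no acidic hydrogen.

**Step 8**
Reactants: 13 (2E)-1-[2,4-bis(benzyloxy)-6-hydroxyphenyl]-3-[(2R,3R)-3-[4-(benzyloxy)-3-methoxyphenyl]-2-(hydroxymethyl)-8-methoxy-2,3-dihydro-1,4-benzodioxin-6-yl]prop-2-en-1-one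
Product: 14 5,7-bis(benzyloxy)-2-[(2R,3R)-3-[4-(benzyloxy)-3-methoxyphenyl]-2-(hydroxymethyl)-8-methoxy-2,3-dihydro-1,4-benzodioxin-6-yl]-4H-chromen-4-one
Conditions: I2 (10 mol %), DMSO, 120 °C
Reagents that add atoms: none
Why: Iodine-catalysed oxidative cyclisation of a 2'-hydroxychalcone, in which 6-endo oxa-Michael closure of ring C, α-iodination and loss of HI give the 4H-chromen-4-one while DMSO reoxidises HI to I2; benzyl ethers, the aliphatic CH2OH and the dioxane ring should not be affected.

**Step 9**
Reactants: 14 5,7-bis(benzyloxy)-2-[(2R,3R)-3-[4-(benzyloxy)-3-methoxyphenyl]-2-(hydroxymethyl)-8-methoxy-2,3-dihydro-1,4-benzodioxin-6-yl]-4H-chromen-4-one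
Product: 15 5'-methoxyhydnocarpin
Conditions: H2 (1 atm), Pd/C (10 wt %), THF/MeOH, rt
Reagents that add atoms: none
Why: Hydrogenolysis of the three aryl benzyl ethers over Pd/C; the ring benzylic C–O bond of the dioxane (a cyclic 2-aryl ether of the flavan type) and the chromenone double bond react far more slowly under these mild conditions, so both stereocentres are kept.

**Compound list**
1 | methyl 3-bromo-4-hydroxy-5-methoxybenzoate | COC(=O)c1cc(Br)c(O)c(OC)c1 | starting material
2 | methyl bromoacetate | COC(=O)CBr | starting material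
3 | methyl 3-bromo-5-methoxy-4-(2-methoxy-2-oxoethoxy)benzoate | COC(=O)COc1c(Br)cc(C(=O)OC)cc1OC | intermediate
4 | methyl formate | COC=O | starting material
5 | sodium 2-[2-bromo-6-methoxy-4-(methoxycarbonyl)phenoxy]-3-methoxy-3-oxoprop-1-en-1-olate (delocalised enolate, geometry mobile; not isolated) | [Na+].[O-]C=C(Oc1c(Br)cc(C(=O)OC)cc1OC)C(=O)OC | intermediate
6 | dimethyl 8-methoxy-1,4-benzodioxine-2,6-dicarboxylate | COC(=O)C1=COc2cc(C(=O)OC)cc(OC)c2O1 | intermediate
7 | [4-(benzyloxy)-3-methoxyphenyl]boronic acid | COc1cc(B(O)O)ccc1OCc1ccccc1 | starting material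
8 | dimethyl (2R,3R)-3-[4-(benzyloxy)-3-methoxyphenyl]-8-methoxy-2,3-dihydro-1,4-benzodioxine-2,6-dicarboxylate (cis) | COc1cc([C@H]2Oc3cc(C(=O)OC)cc(OC)c3O[C@H]2C(=O)OC)ccc1OCc1ccccc1 | intermediate
9 | dimethyl (2S,3R)-3-[4-(benzyloxy)-3-methoxyphenyl]-8-methoxy-2,3-dihydro-1,4-benzodioxine-2,6-dicarboxylate (trans) | COc1cc([C@H]2Oc3cc(C(=O)OC)cc(OC)c3O[C@@H]2C(=O)OC)ccc1OCc1ccccc1 | intermediate
10 | [(2R,3R)-3-[4-(benzyloxy)-3-methoxyphenyl]-8-methoxy-2,3-dihydro-1,4-benzodioxine-2,6-diyl]dimethanol (trans) | COc1cc([C@H]2Oc3cc(CO)cc(OC)c3O[C@@H]2CO)ccc1OCc1ccccc1 | intermediate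
11 | (2R,3R)-3-[4-(benzyloxy)-3-methoxyphenyl]-2-(hydroxymethyl)-8-methoxy-2,3-dihydro-1,4-benzodioxine-6-carbaldehyde | COc1cc([C@H]2Oc3cc(C=O)cc(OC)c3O[C@@H]2CO)ccc1OCc1ccccc1 | intermediate
12 | 1-[2,4-bis(benzyloxy)-6-hydroxyphenyl]ethan-1-one | CC(=O)c1c(O)cc(OCc2ccccc2)cc1OCc1ccccc1 | starting material
13 | (2E)-1-[2,4-bis(benzyloxy)-6-hydroxyphenyl]-3-[(2R,3R)-3-[4-(benzyloxy)-3-methoxyphenyl]-2-(hydroxymethyl)-8-methoxy-2,3-dihydro-1,4-benzodioxin-6-yl]prop-2-en-1-one | COc1cc([C@H]2Oc3cc(/C=C/C(=O)c4c(O)cc(OCc5ccccc5)cc4OCc4ccccc4)cc(OC)c3O[C@@H]2CO)ccc1OCc1ccccc1 | intermediate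
14 | 5,7-bis(benzyloxy)-2-[(2R,3R)-3-[4-(benzyloxy)-3-methoxyphenyl]-2-(hydroxymethyl)-8-methoxy-2,3-dihydro-1,4-benzodioxin-6-yl]-4H-chromen-4-one | COc1cc([C@H]2Oc3cc(-c4cc(=O)c5c(OCc6ccccc6)cc(OCc6ccccc6)cc5o4)cc(OC)c3O[C@@H]2CO)ccc1OCc1ccccc1 | intermediate
15 | 5'-methoxyhydnocarpin, 5,7-dihydroxy-2-[(2R,3R)-3-(4-hydroxy-3-methoxyphenyl)-2-(hydroxymethyl)-8-methoxy-2,3-dihydro-1,4-benzodioxin-6-yl]-4H-chromen-4-one | COc1cc([C@H]2Oc3cc(-c4cc(=O)c5c(O)cc(O)cc5o4)cc(OC)c3O[C@@H]2CO)ccc1O | target

**Step count and risks**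
Total steps: 9. Longest linear sequence: 9 steps (1 to 15).

Steps most likely to fail:

1. Step 3 (key step, proposed new method). What may go wrong:
   - carbometalation of the trisubstituted, doubly oxygen-substituted alkene may be slower than protodeboronation of the boronic acid;
   - the rhodium enolate may open the ring by β-aryloxide elimination instead of being protonated;
   - facial selectivity may be low.

   Fallback (known chemistry, the same bond made as an sp2–sp2 coupling), setting out from 6: C-3 lithiation with LDA (THF, −78 °C) and quenching with I2 should give dimethyl 3-iodo-8-methoxy-1,4-benzodioxine-2,6-dicarboxylate F1. Suzuki–Miyaura coupling with 7 (Pd(PPh3)4, K2CO3, dioxane/H2O, 80 °C) should give dimethyl 3-[4-(benzyloxy)-3-methoxyphenyl]-8-methoxy-1,4-benzodioxine-2,6-dicarboxylate F2. Syn hydrogenation of the tetrasubstituted double bond with [Ir(cod)(PCy3)(py)]PF6 (H2, CH2Cl2), which spares the benzyl ether, should give the racemic cis-diester F3. NaOMe in MeOH, as in step 4, should give the racemic trans-diester F4. Preparative chromatography on a chiral stationary phase then returns to the route at 9.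

2. Step 4. What may go wrong: the ester enolate may open the ring by E1cB loss of the aryloxide on C-3 and reclose by oxa-Michael addition, which would erode the C-3 configuration (partial racemisation during the epimerisation).

   Fallback, setting out from 6, epimerises the other centre under acid instead. The arylation of step 3 is run with the BINAP enantiomer that delivers 3S, and the cis adduct, dimethyl (2S,3S)-3-[4-(benzyloxy)-3-methoxyphenyl]-8-methoxy-2,3-dihydro-1,4-benzodioxine-2,6-dicarboxylate F5, is separated from any trans isomer by chromatography. LiAlH4 reduction should give the cis-diol [(2R,3S)-3-[4-(benzyloxy)-3-methoxyphenyl]-8-methoxy-2,3-dihydro-1,4-benzodioxine-2,6-diyl]dimethanol F6. MnO2 should give the cis-hydroxy aldehyde (2R,3S)-3-[4-(benzyloxy)-3-methoxyphenyl]-2-(hydroxymethyl)-8-methoxy-2,3-dihydro-1,4-benzodioxine-6-carbaldehyde F7. Catalytic BF3·OEt2 (CH2Cl2, 0 °C) should then ionise the C3–O4 bond reversibly to the 4-benzyloxy-3-methoxybenzyl cation; reclosure by the phenol gives the trans ring with the non-acidic C-2 untouched. The fallback returns to the route at 11.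

3. Step 2. What may go wrong: retro-Claisen loss of the formyl group, or sluggish O-arylation of the weakly nucleophilic enolate oxygen in the hot copper stage.

   Fallback, setting out from 3, closes the ring at the saturated level and dehydrogenates afterwards. Aldol hydroxymethylation (LDA, THF, −78 °C; then monomeric formaldehyde) should give racemic methyl 3-bromo-4-[(1-hydroxy-3-methoxy-3-oxopropan-2-yl)oxy]-5-methoxybenzoate F8. Palladium-catalysed intramolecular C–O coupling of the primary alcohol with the aryl bromide (Pd(OAc)2, 2-(di-tert-butylphosphino)-1,1'-binaphthyl, Cs2CO3, toluene, 70 °C) should give racemic dimethyl 8-methoxy-2,3-dihydro-1,4-benzodioxine-2,6-dicarboxylate F9. Radical bromination (NBS, benzoyl peroxide, PhCF3, reflux) should give dimethyl 2,3-dibromo-8-methoxy-2,3-dihydro-1,4-benzodioxine-2,6-dicarboxylate F10. NaI in acetone removes both bromine atoms and returns to the route at 6.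

**Further compounds**
F1 | step 3 | dimethyl 3-iodo-8-methoxy-1,4-benzodioxine-2,6-dicarboxylate | COC(=O)C1=C(I)Oc2cc(C(=O)OC)cc(OC)c2O1
F2 | step 3 | dimethyl 3-[4-(benzyloxy)-3-methoxyphenyl]-8-methoxy-1,4-benzodioxine-2,6-dicarboxylate | COC(=O)C1=C(c2ccc(OCc3ccccc3)c(OC)c2)Oc2cc(C(=O)OC)cc(OC)c2O1
F3 | step 3 | racemic cis-diester (8 together with its (2S,3S) enantiomer) | COc1cc([C@H]2Oc3cc(C(=O)OC)cc(OC)c3O[C@H]2C(=O)OC)ccc1OCc1ccccc1.COc1cc([C@@H]2Oc3cc(C(=O)OC)cc(OC)c3O[C@@H]2C(=O)OC)ccc1OCc1ccccc1
F4 | step 3 | racemic trans-diester (9 together with its (2R,3S) enantiomer) | COc1cc([C@H]2Oc3cc(C(=O)OC)cc(OC)c3O[C@@H]2C(=O)OC)ccc1OCc1ccccc1.COc1cc([C@@H]2Oc3cc(C(=O)OC)cc(OC)c3O[C@H]2C(=O)OC)ccc1OCc1ccccc1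
F5 | step 4 | dimethyl (2S,3S)-3-[4-(benzyloxy)-3-methoxyphenyl]-8-methoxy-2,3-dihydro-1,4-benzodioxine-2,6-dicarboxylate (cis, single enantiomer) | COc1cc([C@@H]2Oc3cc(C(=O)OC)cc(OC)c3O[C@@H]2C(=O)OC)ccc1OCc1ccccc1
F6 | step 4 | [(2R,3S)-3-[4-(benzyloxy)-3-methoxyphenyl]-8-methoxy-2,3-dihydro-1,4-benzodioxine-2,6-diyl]dimethanol (cis) | COc1cc([C@@H]2Oc3cc(CO)cc(OC)c3O[C@@H]2CO)ccc1OCc1ccccc1
F7 | step 4 | (2R,3S)-3-[4-(benzyloxy)-3-methoxyphenyl]-2-(hydroxymethyl)-8-methoxy-2,3-dihydro-1,4-benzodioxine-6-carbaldehyde (cis) | COc1cc([C@@H]2Oc3cc(C=O)cc(OC)c3O[C@@H]2CO)ccc1OCc1ccccc1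
F8 | step 2 | methyl 3-bromo-4-[(1-hydroxy-3-methoxy-3-oxopropan-2-yl)oxy]-5-methoxybenzoate (racemic) | COC(=O)C(CO)Oc1c(Br)cc(C(=O)OC)cc1OC
F9 | step 2 | dimethyl 8-methoxy-2,3-dihydro-1,4-benzodioxine-2,6-dicarboxylate (racemic) | COC(=O)C1COc2cc(C(=O)OC)cc(OC)c2O1
F10 | step 2 | dimethyl 2,3-dibromo-8-methoxy-2,3-dihydro-1,4-benzodioxine-2,6-dicarboxylate | COC(=O)C1(Br)C(Br)Oc2cc(C(=O)OC)cc(OC)c2O1
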